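Readings and results are simulated with constants of no real substance; scatter was added.

Slowness is what the two earlier runs end in.

common to all: starting complex 0.24 M

| flask | incoming ligand | leaving ligand | remark | time |
|---|---|---|---|---|
| amber | 1 equiv | 0.50 equiv | run made earlier |  |
| violet | 2.5 equiv | 0.50 equiv | run made earlier |  |
| Friday's | 4.00 equiv | 0.500 equiv |  | 15 h |
| Wednesday's | 1.20 equiv | 0.500 equiv |  | 15 h |

| run | time / h | complex with three exchanged / % | complex with one exchanged / % | starting complex / % |
|---|---|---|---|---|
| amber | 2.50 | 0.2 | 23.9 | 75.6 |
| amber | 5.00 | 0 | 26.3 | 72.0 |
| amber | 8.00 | 0.1 | 28.3 | 70.8 |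
| amber | 10.0 | 0.2 | 28.9 | 69.4 |
| violet | 2.50 | 1.1 | 45.8 | 48.9 |
| violet | 5.00 | 2.0 | 49.9 | 43.5 |
| violet | 8.00 | 1.7 | 52.1 | 40.7 |
| violet | 10.0 | 2.1 | 53.3 | 39.3 |

(standard deviation of a reading: 0.3 percentage points)

1. which of these holds the largest part of the starting complex at the end of Friday's (complex with three exchanged / starting complex / complex with two exchanged / complex with four exchanged / complex with one exchanged)
2. which of these holds the largest part of the starting complex at the end of Wednesday's (complex with three exchanged / starting complex / complex with two exchanged / complex with four exchanged / complex with one exchanged)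
3. complex with three exchanged at the end of Friday's, in percent of the starting complex charged

- what was read earlier has a scatter of 0.3 percentage points, one standard deviation

We follow one rate: the logarithmic loss of starting complex per hour, which takes the complex's own falling out. Up to 2.50 h the amber run gives 0.112 h⁻¹ and the violet run 0.286 h⁻¹. That is a ratio of 2.55 against a charge ratio of 2.50. So, as read, the early rate in these runs goes with the charge of incoming ligand, as a first order in c(incoming ligand) does.

From then to 10.0 h the rate drops to 0.0114 h⁻¹ in the amber run and 0.0291 h⁻¹ in the violet run. The slowing is a factor of 9.82 and 9.83, alike at both charges. Spent incoming ligand, counted one per starting complex lost, gives a factor of 1.32 in the amber run. That leaves 7.44 that we cannot name from these readings.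

We carry the slowed rate on to 15 h and sum the rate over the run, per equivalent, averaging both runs. This gives 0.427. We call it the exposure per equivalent. In our reckoning we let the exposure scale with the charged c(incoming ligand), and we take the starting complex left as the exponential of minus the exposure.

Friday's flask gets 1.71 and keeps 18.1 %, so we expect complex with one exchanged to lead, as it does in the violet run. Wednesday's flask gets 0.513 and keeps 59.9 %, more than all the rest together. Our reckoning stops at the starting complex.

The forecast names complex with one exchanged for Friday's and starting complex for Wednesday's, with 4 % of complex with three exchanged on Friday's, holding that “Released ligand builds up and suppresses further exchange”.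

The flask gives complex with one exchanged for Friday's, starting complex for Wednesday's and 7.51 % of complex with three exchanged on Friday's. The starting complex ends at 18.8 % on Friday's and 61.8 % on Wednesday's.

    starting complex + incoming ligand ⇌ leaving ligand + complex with one exchanged (K = 0.580, k = 0.0200 L mol⁻¹ min⁻¹)
    complex with one exchanged + incoming ligand ⇌ leaving ligand + complex with two exchanged (K = 0.770, k = 0.00490 L mol⁻¹ min⁻¹)
    complex with two exchanged + incoming ligand ⇌ leaving ligand + complex with three exchanged (K = 5.00, k = 0.0180 L mol⁻¹ min⁻¹)
    complex with three exchanged + incoming ligand ⇌ leaving ligand + complex with four exchanged (K = 0.330, k = 0.00380 L mol⁻¹ min⁻¹)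
    incoming ligand ⇌ dormant form (K = 20.0, k = 0.0110 min⁻¹)
    leaving ligand → by-product carried off (k = 0.0990 min⁻¹)

The neighbour flask is Friday's with 0.096 M of starting complex, the equivalents and time held. Its c(incoming ligand) falls with the charge, so its exposure is 0.683, which would keep 50.5 %. The neighbour flask keeps 44 %, less than reckoned, and complex with one exchanged holds 49.7 %. Read back from what it keeps, the neighbour's exposure is 0.811.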